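The route rests on the C-8–C-8a bond (azulene numbering), which links the acyloxy-bearing allylic carbon to the methyl-bearing quaternary fusion carbon. It lies between the C-6=C-7 alkene and the C-3a–C-4 unit of the seven-membered ring, the pattern of a cyclohepta-1,4-diene, so it can be closed by [3,3] ring expansion of a cis-1,2-dialkenylcyclopropane. In one flask, an alkenoylsilane holding the complete five-membered ring (cut from (R)-terpinen-4-ol with its C-3 carbinol) and a 4-alkoxybutenone enolate give, by Brook rearrangement and cyclopropanation, a cyclopropanolate whose anionic oxy-Cope shift forms the seven-membered ring, C-8 and C-8a.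

Key step: step 6

Remark: (R)-(−)-terpinen-4-ol is assumed to be used enantiomerically pure (commercial material of lower enantiomeric purity would first have to be enriched).
Remark: locants are the azulene locants of 22 throughout; "methyl face" is the face of the bicycle that carries the 8a-methyl group, "opposite face" the other one.

Step 1
Reactants: 1 (R)-(−)-terpinen-4-ol
Product: 2 triethylsilyl ether of 1
Conditions: TESOTf, 2,6-lutidine, CH2Cl2, −78 → 0 °C
Reagents that add atoms: triethylsilyl trifluoromethanesulfonate, CC[Si](CC)(CC)OS(=O)(=O)C(F)(F)F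
Why: O-Silylation of the hindered tertiary alcohol with a silyl triflate and a pyridine base is reliable and masks the carbinol for the carbanion steps ahead, leaving the only stereocenter untouched.

Step 2
Reactants: 2 triethylsilyl ether
Product: 5 (5S)-2-methyl-5-(propan-2-yl)-5-(triethylsilyloxy)cyclopent-1-ene-1-carbaldehyde, via ozonide 3 (not isolated), via keto aldehyde 4 (not isolated)
Conditions: O3, CH2Cl2, −78 °C; Me2S, −78 °C → rt; then piperidine, AcOH, 40 °C
Reagents that add atoms: ozone, [O-][O+]=O
Why: Ozonolysis of the single alkene (through ozonide 3, reduced by Me2S) gives keto aldehyde 4, whose aldehyde-derived enamine attacks the methyl ketone in an intramolecular aldol condensation (piperidinium acetate) that should close the five-membered ring faster than silanolate is lost; the carbinol center is not involved (its descriptor changes from R to S by priority only).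

Step 3
Reactants: 5 cyclopentene carbaldehyde
Product: 6 α-hydroxysilane (both carbinol epimers)
Conditions: PhMe2SiLi, THF, −78 °C; AcOH, −78 °C
Reagents that add atoms: dimethyl(phenyl)silyllithium, [Li][Si](C)(C)c1ccccc1
Why: 1,2-Addition of a silyllithium reagent to the aldehyde gives the α-hydroxysilane, the cold acidic quench preventing Brook rearrangement of the lithium alkoxide; the new carbinol center forms without control and is removed in step 4.

Step 4
Reactants: 6 α-hydroxysilane
Product: 7 alkenoylsilane
Conditions: Dess–Martin periodinane, CH2Cl2, 0 °C → rt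
Reagents that add atoms: none
Why: Oxidation of an α-hydroxysilane to the acylsilane with the Dess–Martin reagent proceeds under non-basic conditions that do not trigger Brook rearrangement, and no stereocenter is created.

Step 5
Reactants: 8 but-3-yn-2-one
Product: 9 (3E)-4-[(4-methoxyphenyl)methoxy]but-3-en-2-one
Conditions: 4-methoxybenzyl alcohol, DABCO (10 mol %), CH2Cl2, 0 °C → rt
Reagents that add atoms: 4-methoxybenzyl alcohol, COc1ccc(CO)cc1
Why: Amine-catalysed oxa-Michael addition of the alcohol to the ynone gives the β-alkoxy enone as the thermodynamically favoured E isomer.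

Step 6
Reactants: 7 alkenoylsilane; 9 alkoxy enone
Product: 14 bicyclic dienyl triflate (C-6 triflate; C-3a=C-4 silyl enol ether; 8-PMB ether), via lithium dienolate 10 (not isolated), via silyl carbinolate 11 (not isolated), via dialkenylcyclopropanolate 12 (not isolated), via cycloheptadienolate 13 (not isolated)
Conditions: 9, LiN(i-Pr)2, THF, −80 °C; then 7, −80 → −30 °C; then 2-[N,N-bis(trifluoromethylsulfonyl)amino]-5-chloropyridine, −78 → 0 °C
Reagents that add atoms: N-(5-chloropyridin-2-yl)-1,1,1-trifluoro-N-(trifluoromethylsulfonyl)methanesulfonamide, FC(F)(F)S(=O)(=O)N(c1ccc(Cl)cn1)S(=O)(=O)C(F)(F)F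
Why: The kinetic dienolate 10 adds to the acylsilane carbonyl to give 11, silicon then shifts from carbon to oxygen (1,2-Brook rearrangement) as the carbon closes onto the ketone to give the cis-1,2-dialkenylcyclopropanolate 12, and its alkoxide-accelerated [3,3] shift cleaves the cyclopropane bond and forms C-8–C-8a to give enolate 13, which is triflated on oxygen. The closest known reaction type is the Brook rearrangement-mediated [3+4] annulation of alkenoylsilanes with enolates of alkenyl methyl ketones, an anionic oxy-Cope rearrangement of a cis-1,2-divinylcyclopropanediol monosilyl ether. The three-membered ring closes by 3-exo-trig addition of the carbanion to the ketone and the seven-membered ring by the [3,3]-sigmatropic ring expansion through a boat transition state. C-8a is set by the face of the cyclopentene on which the cyclopropane bond lies, expected anti to the 3-isopropyl group under control of the C-3 stereocenter from 1, and C-8 is set relative to it by the boat geometry, in which the E-alkoxy group is exo and the methyl group on the ring alkene is endo, so that the ether oxygen ends trans to the 8a-methyl group. The step needs kinetic deprotonation of the methyl group of 9, cyclopropanation in place of direct five-membered ring closure, and O-triflation of one defined enolate; the fully substituted allyl terminus, the aprotic medium and the low temperature (no loss of the β-alkoxide from 13) secure these.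

Step 7
Reactants: 14 dienyl triflate
Product: 15 C-6 methyl diene (silyl enol ether retained)
Conditions: MeZnCl, Pd(PPh3)4 (5 mol %), THF, rt → 40 °C
Reagents that add atoms: methylzinc chloride, C[Zn]Cl
Why: Negishi cross-coupling of the alkenyl triflate installs the C-6 methyl group without moving the double bond, and the neutral organozinc leaves the silyl enol ether and both other ethers intact; no stereocenter is touched.

Step 8
Reactants: 15 methyl diene
Product: 17 trans-fused C-4 ketone, via lithium enolate 16 (not isolated)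
Conditions: MeLi, THF, 0 °C; then AcOH, THF, −78 °C
Reagents that add atoms: none
Why: MeLi cleaves the silyl enol ether to the regiodefined enolate 16, and kinetic protonation at C-3a should occur on the opposite face, which is not flanked by the 8a-methyl and 3-isopropyl groups, to give the trans ring fusion (kinetic enolate protonation), the cold acidic quench avoiding equilibration and alkene migration.

Step 9
Reactants: 17 trans-fused ketone
Product: 18 C-4 alcohol (hydroxyl on the methyl face)
Conditions: LiBH(s-Bu)3 (L-Selectride), THF, −78 °C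
Reagents that add atoms: none
Why: Substrate-controlled reduction with a bulky hydride at −78 °C should deliver hydride from the opposite face, away from the 1,3-related 8a-methyl and the 3-isopropyl group, placing the new hydroxyl on the methyl face without epimerising C-3a.

Step 10
Reactants: 18 C-4 alcohol
Product: 19 4-(tert-butyldimethylsilyloxy)benzoate
Conditions: 4-(TBSO)C6H4CO2H, 2,4,6-trichlorobenzoyl chloride, Et3N, THF, rt; then 18, DMAP, toluene, 60 °C
Reagents that add atoms: 4-[(tert-butyldimethylsilyl)oxy]benzoic acid, CC(C)(C)[Si](C)(C)Oc1ccc(cc1)C(=O)O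
Why: Yamaguchi esterification through the mixed anhydride acylates the hindered secondary alcohol with retention at C-4, the phenol being carried as a silyl ether.

Step 11
Reactants: 19 aryl ester
Product: 20 C-8 allylic alcohol
Conditions: DDQ, CH2Cl2/pH 7 buffer, 0 °C
Reagents that add atoms: none
Why: Oxidative cleavage of the 4-methoxybenzyl ether with DDQ frees the C-8 hydroxyl and tolerates the silyl ethers, the ester and the trisubstituted alkene; no stereocenter is affected.

Step 12
Reactants: 20 allylic alcohol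
Product: 21 bis-silylated diester
Conditions: isovaleryl chloride, pyridine, DMAP (cat.), CH2Cl2, 0 °C → rt
Reagents that add atoms: 3-methylbutanoyl chloride, CC(C)CC(=O)Cl
Why: DMAP-catalysed O-acylation of the only free hydroxyl installs the isovalerate with retention at C-8.

Step 13
Reactants: 21 bis-silylated diester
Product: 22 target
Conditions: HF·pyridine, THF/pyridine, 0 °C → rt
Reagents that add atoms: none
Why: Fluoride-mediated desilylation removes the aryl and the tertiary alkyl silyl ether in one operation under conditions that spare both esters and the allylic system.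

Compound list
1 | (R)-(−)-terpinen-4-ol, (1R)-4-methyl-1-(propan-2-yl)cyclohex-3-en-1-ol | CC1=CC[C@@](O)(C(C)C)CC1 | starting material
2 | triethyl{[(1R)-4-methyl-1-(propan-2-yl)cyclohex-3-en-1-yl]oxy}silane | CC1=CC[C@@](O[Si](CC)(CC)CC)(C(C)C)CC1 | intermediate
3 | secondary ozonide of 2 (1,2,4-trioxolane bridging the former alkene carbons, both diastereomers, carbinol carbon as in 2; not isolated) | CC12CC[C@](O[Si](CC)(CC)CC)(C(C)C)CC(OO1)O2 | intermediate
4 | (3R)-6-oxo-3-(propan-2-yl)-3-(triethylsilyloxy)heptanal (not isolated) | CC(=O)CC[C@](O[Si](CC)(CC)CC)(C(C)C)CC=O | intermediate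
5 | (5S)-2-methyl-5-(propan-2-yl)-5-(triethylsilyloxy)cyclopent-1-ene-1-carbaldehyde | O=CC1=C(C)CC[C@]1(O[Si](CC)(CC)CC)C(C)C | intermediate
6 | [dimethyl(phenyl)silyl][(5S)-2-methyl-5-(propan-2-yl)-5-(triethylsilyloxy)cyclopent-1-en-1-yl]methanol, both carbinol epimers | OC([Si](C)(C)c1ccccc1)C1=C(C)CC[C@]1(O[Si](CC)(CC)CC)C(C)C | intermediate
7 | [dimethyl(phenyl)silyl][(5S)-2-methyl-5-(propan-2-yl)-5-(triethylsilyloxy)cyclopent-1-en-1-yl]methanone | O=C([Si](C)(C)c1ccccc1)C1=C(C)CC[C@]1(O[Si](CC)(CC)CC)C(C)C | intermediate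
8 | but-3-yn-2-one | CC(=O)C#C | starting material
9 | (3E)-4-[(4-methoxyphenyl)methoxy]but-3-en-2-one | CC(=O)/C=C/OCc1ccc(OC)cc1 | intermediate
10 | lithium (3E)-4-[(4-methoxyphenyl)methoxy]buta-1,3-dien-2-olate (not isolated) | [Li]OC(=C)/C=C/OCc1ccc(OC)cc1 | intermediate
11 | lithium (4E)-1-[dimethyl(phenyl)silyl]-5-[(4-methoxyphenyl)methoxy]-1-[(5S)-2-methyl-5-(propan-2-yl)-5-(triethylsilyloxy)cyclopent-1-en-1-yl]-3-oxopent-4-en-1-olate, carbinolate carbon undefined (not isolated) | [Li]OC(CC(=O)/C=C/OCc1ccc(OC)cc1)([Si](C)(C)c1ccccc1)C1=C(C)CC[C@]1(O[Si](CC)(CC)CC)C(C)C | intermediate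
12 | lithium 2-[dimethyl(phenyl)silyloxy]-1-{(E)-2-[(4-methoxyphenyl)methoxy]ethenyl}-2-[(5S)-2-methyl-5-(propan-2-yl)-5-(triethylsilyloxy)cyclopent-1-en-1-yl]cyclopropan-1-olate; the two alkenyl groups cis, the cyclopropane bond that breaks on the cyclopentene face anti to isopropyl (not isolated) | [Li]O[C@]1(/C=C/OCc2ccc(OC)cc2)C[C@@]1(O[Si](C)(C)c2ccccc2)C1=C(C)CC[C@]1(O[Si](CC)(CC)CC)C(C)C | intermediate
13 | lithium 4-[dimethyl(phenyl)silyloxy]-8-[(4-methoxyphenyl)methoxy]-8a-methyl-3-(propan-2-yl)-3-(triethylsilyloxy)-1,2,3,5,8,8a-hexahydroazulen-6-olate; 3-O and 8-O on the opposite face, 3-isopropyl on the methyl face (not isolated) | [Li]OC1=C[C@@H](OCc3ccc(OC)cc3)[C@@]2(C)CC[C@](O[Si](CC)(CC)CC)(C(C)C)C2=C(O[Si](C)(C)c2ccccc2)C1 | intermediate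
14 | 4-[dimethyl(phenyl)silyloxy]-8-[(4-methoxyphenyl)methoxy]-8a-methyl-3-(propan-2-yl)-3-(triethylsilyloxy)-1,2,3,5,8,8a-hexahydroazulen-6-yl trifluoromethanesulfonate; 3-O and 8-O on the opposite face, 3-isopropyl on the methyl face | FC(F)(F)S(=O)(=O)OC1=C[C@@H](OCc3ccc(OC)cc3)[C@@]2(C)CC[C@](O[Si](CC)(CC)CC)(C(C)C)C2=C(O[Si](C)(C)c2ccccc2)C1 | intermediate
15 | 4-[dimethyl(phenyl)silyloxy]-8-[(4-methoxyphenyl)methoxy]-6,8a-dimethyl-3-(propan-2-yl)-3-(triethylsilyloxy)-1,2,3,5,8,8a-hexahydroazulene; stereocenters as in 14 | CC1=C[C@@H](OCc3ccc(OC)cc3)[C@@]2(C)CC[C@](O[Si](CC)(CC)CC)(C(C)C)C2=C(O[Si](C)(C)c2ccccc2)C1 | intermediate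
16 | lithium 8-[(4-methoxyphenyl)methoxy]-6,8a-dimethyl-3-(propan-2-yl)-3-(triethylsilyloxy)-1,2,3,5,8,8a-hexahydroazulen-4-olate; stereocenters as in 14 (not isolated) | CC1=C[C@@H](OCc3ccc(OC)cc3)[C@@]2(C)CC[C@](O[Si](CC)(CC)CC)(C(C)C)C2=C(O[Li])C1 | intermediate
17 | 8-[(4-methoxyphenyl)methoxy]-6,8a-dimethyl-3-(propan-2-yl)-3-(triethylsilyloxy)-2,3,3a,5,8,8a-hexahydroazulen-4(1H)-one; trans-fused, 3a-H, 3-O and 8-O on the opposite face, 3-isopropyl on the methyl face | CC1=C[C@@H](OCc3ccc(OC)cc3)[C@@]2(C)CC[C@](O[Si](CC)(CC)CC)(C(C)C)[C@@H]2C(=O)C1 | intermediate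
18 | 8-[(4-methoxyphenyl)methoxy]-6,8a-dimethyl-3-(propan-2-yl)-3-(triethylsilyloxy)-1,2,3,3a,4,5,8,8a-octahydroazulen-4-ol; as 17, 4-OH on the methyl face | CC1=C[C@@H](OCc3ccc(OC)cc3)[C@@]2(C)CC[C@](O[Si](CC)(CC)CC)(C(C)C)[C@@H]2[C@H](O)C1 | intermediate
19 | 4-[(tert-butyldimethylsilyl)oxy]benzoate of 18 at O-4 | CC1=C[C@@H](OCc3ccc(OC)cc3)[C@@]2(C)CC[C@](O[Si](CC)(CC)CC)(C(C)C)[C@@H]2[C@H](OC(=O)c2ccc(O[Si](C)(C)C(C)(C)C)cc2)C1 | intermediate
20 | 8-hydroxy-6,8a-dimethyl-3-(propan-2-yl)-3-(triethylsilyloxy)-1,2,3,3a,4,5,8,8a-octahydroazulen-4-yl 4-[(tert-butyldimethylsilyl)oxy]benzoate; stereocenters as in 19 | CC1=C[C@@H](O)[C@@]2(C)CC[C@](O[Si](CC)(CC)CC)(C(C)C)[C@@H]2[C@H](OC(=O)c2ccc(O[Si](C)(C)C(C)(C)C)cc2)C1 | intermediate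
21 | 6,8a-dimethyl-8-[(3-methylbutanoyl)oxy]-3-(propan-2-yl)-3-(triethylsilyloxy)-1,2,3,3a,4,5,8,8a-octahydroazulen-4-yl 4-[(tert-butyldimethylsilyl)oxy]benzoate; stereocenters as in 22 | CC1=C[C@@H](OC(=O)CC(C)C)[C@@]2(C)CC[C@](O[Si](CC)(CC)CC)(C(C)C)[C@@H]2[C@H](OC(=O)c2ccc(O[Si](C)(C)C(C)(C)C)cc2)C1 | intermediate
22 | (3S,3aS,4R,8R,8aS)-3-hydroxy-6,8a-dimethyl-8-[(3-methylbutanoyl)oxy]-3-(propan-2-yl)-1,2,3,3a,4,5,8,8a-octahydroazulen-4-yl 4-hydroxybenzoate (3-OH, 3a-H and 8-O on the opposite face; 3-isopropyl and 4-O on the methyl face) | CC1=C[C@@H](OC(=O)CC(C)C)[C@@]2(C)CC[C@](O)(C(C)C)[C@@H]2[C@H](OC(=O)c2ccc(O)cc2)C1 | target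

Total step count: 13. Longest linear sequence: 12 steps (steps 1–4 and 6–13; step 5 makes the second fragment).

Steps most likely to fail

1. Step 6. The cascade may stall after carbonyl addition (no Brook rearrangement and ring closure at the hindered carbinolate), the boat transition state may be slowed by the endo methyl group, or the cyclopropane may form on the isopropyl face (poor facial selectivity). The fallback closes the same bond by a reductive carbonyl–enone coupling; it sets out from 5 and returns to the route at 21. The dianion of 3-methylbut-2-enoic acid (LiN(i-Pr)2, THF, −78 °C → rt) adds through its γ-carbon to 5 and lactonises on acidification to dihydropyranone F1. LiAlH4 opens the lactone to (Z)-diol F2, and Dess–Martin periodinane oxidises both allylic alcohols to (Z)-keto enal F3. SmI2 (THF, t-BuOH, −78 °C) then couples the aldehyde carbon with the enone β-carbon to give hydroxy ketone F4 (C-8 epimers to be separated). Isovaleryl chloride/DMAP gives keto ester F5, LiBH(s-Bu)3 reduces it to alcohol F6, and Yamaguchi esterification with 4-(TBSO)benzoic acid gives 21.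

2. Step 8. Protonation may occur on the methyl face, or the ketone may equilibrate at C-3a to the cis-fused isomer or let the C-6 alkene move into conjugation during work-up. The fallback replaces proton delivery by irreversible hydrogen-atom transfer under non-basic conditions; it sets out from 15 and returns at 17. Enolate 16, generated with MeLi as before, is trapped with PhSeBr at −78 °C as α-phenylselanyl ketone F7. Bu3SnH with Et3B/O2 (toluene, −78 °C) then reduces the planar α-keto radical from the less hindered opposite face.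

3. Step 9. Hydride may be delivered to the methyl face instead (the 3-silyloxy group lies on the opposite face), so that facial selectivity is poor or reversed. The fallback sets out from 17 and returns at 19. The reduction is then run to give the C-4 epimer, alcohol F8, and the aroyl ester is introduced with inversion by a Mitsunobu reaction (4-(TBSO)benzoic acid, PPh3, DIAD, toluene).

Further compounds
F1 | step 6 | 4-methyl-6-[(5S)-2-methyl-5-(propan-2-yl)-5-(triethylsilyloxy)cyclopent-1-en-1-yl]-5,6-dihydro-2H-pyran-2-one (both C-6 epimers) | CC1=CC(=O)OC(C1)C1=C(C)CC[C@]1(O[Si](CC)(CC)CC)C(C)C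
F2 | step 6 | (2Z)-3-methyl-5-[(5S)-2-methyl-5-(propan-2-yl)-5-(triethylsilyloxy)cyclopent-1-en-1-yl]pent-2-ene-1,5-diol (both C-5 epimers) | OC/C=C(/C)CC(O)C1=C(C)CC[C@]1(O[Si](CC)(CC)CC)C(C)C
F3 | step 6 | (2Z)-3-methyl-5-[(5S)-2-methyl-5-(propan-2-yl)-5-(triethylsilyloxy)cyclopent-1-en-1-yl]-5-oxopent-2-enal | O=C/C=C(/C)CC(=O)C1=C(C)CC[C@]1(O[Si](CC)(CC)CC)C(C)C
F4 | step 6 | 8-hydroxy-6,8a-dimethyl-3-(propan-2-yl)-3-(triethylsilyloxy)-2,3,3a,5,8,8a-hexahydroazulen-4(1H)-one; stereocenters as in 17 | CC1=C[C@@H](O)[C@@]2(C)CC[C@](O[Si](CC)(CC)CC)(C(C)C)[C@@H]2C(=O)C1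
F5 | step 6 | 3-methylbutanoate of F4 at O-8 | CC1=C[C@@H](OC(=O)CC(C)C)[C@@]2(C)CC[C@](O[Si](CC)(CC)CC)(C(C)C)[C@@H]2C(=O)C1
F6 | step 6 | 4-hydroxy-6,8a-dimethyl-3-(propan-2-yl)-3-(triethylsilyloxy)-1,2,3,3a,4,5,8,8a-octahydroazulen-8-yl 3-methylbutanoate; 4-OH on the methyl face | CC1=C[C@@H](OC(=O)CC(C)C)[C@@]2(C)CC[C@](O[Si](CC)(CC)CC)(C(C)C)[C@@H]2[C@H](O)C1
F7 | step 8 | 3a-(phenylselanyl) derivative of ketone 17 (C-3a configuration undefined) | CC1=C[C@@H](OCc3ccc(OC)cc3)[C@@]2(C)CC[C@](O[Si](CC)(CC)CC)(C(C)C)C2([Se]c2ccccc2)C(=O)C1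
F8 | step 9 | C-4 epimer of alcohol 18 (4-OH on the opposite face) | CC1=C[C@@H](OCc3ccc(OC)cc3)[C@@]2(C)CC[C@](O[Si](CC)(CC)CC)(C(C)C)[C@@H]2[C@@H](O)C1
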